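The hydroxylated ring is cut between C-2' (the ring CH2) and the carbinol C-3'. In the ring ketone that precedes the exocyclic C-6'=C-7' bond, C-2' lies β to the C-6' carbonyl through the quaternary C-1', and C-3' is the γ-carbon of the enone, so a homoenolate at C-2' can attack an aldehyde at C-3'. The key step therefore isomerises a spiro cyclopropanol lactol (cyclopropane C-6'/C-1'/C-2', lactol carbon C-3', cis C-4'=C-5') with a chiral zinc amino-alkoxide catalyst into (S)-4-hydroxy-2,6,6-trimethylcyclohex-2-enone, closing the six-membered ring and setting the only stereocentre. Two retro C14 phosphonium units, a C12 dialdehyde and a late single dehydration complete the carotenoid.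

Key step: step 6

Remarks on the chemistry:
- Carotenoid numbering is used, unprimed for the cyclohexadienylidene end and primed for the hydroxylated end.
- Assumption: the geometry of the two exocyclic ring double bonds (chain on the side of the gem-dimethyl carbon) and the all-trans chain are taken to be the thermodynamically preferred arrangement, so the equilibration in step 12 and the cation-mediated dehydration in step 13 converge on the target geometry.
- Both end groups come from the same phosphonium salt 18 in one twofold olefination. This gives the C2-symmetric diol 25, whose two ends are equivalent, and the stereocentre of one end is removed on purpose in step 13.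

Step 1
Reactants: 1 1-methoxy-2-methyl-1-(trimethylsilyloxy)prop-1-ene
Product: 2 1-methoxy-2,2-dimethyl-1-(trimethylsilyloxy)cyclopropane (racemic)
Conditions: Et2Zn, CH2I2, pentane, 0 °C to rt; pyridine, then aq. NaHCO3
Reagents that add atoms: diiodomethane, ICI
Why: Simmons–Smith cyclopropanation (Furukawa variant) of the electron-rich ketene silyl acetal; the hydrocarbon solvent and the basic quench should keep zinc halide from opening the cyclopropanone acetal.

Step 2
Reactants: 2 1-methoxy-2,2-dimethyl-1-(trimethylsilyloxy)cyclopropane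
Product: 3 1-methoxy-2,2-dimethylcyclopropan-1-ol (racemic cyclopropanone hemiketal)
Conditions: MeOH, rt, 12 h; evaporation
Reagents that add atoms: none
Why: Methanolysis of the O–Si bond should give the hemiketal, a storable equivalent of 2,2-dimethylcyclopropanone.

Step 3
Reactants: 4 but-2-yn-1-ol
Product: 6 (2Z)-3-iodobut-2-en-1-ol, via cyclic alkenylalanate 5 (not isolated)
Conditions: NaAlH2(OCH2CH2OMe)2 (1.05 equiv), Et2O, 0 °C to rt; then I2, THF, −78 °C to 0 °C
Reagents that add atoms: iodine, II
Why: Hydroxyl-directed trans-hydroalumination places aluminium on C-3 inside a five-membered alkoxyalanate, and iodinolysis with retention should give the iodide with iodine cis to CH2OH.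

Step 4
Reactants: 6 (2Z)-3-iodobut-2-en-1-ol, 3 1-methoxy-2,2-dimethylcyclopropan-1-ol
Product: 9 1-[(2Z)-4-hydroxybut-2-en-2-yl]-2,2-dimethylcyclopropan-1-ol (racemic), via dilithio alkenyl alkoxide 7 (not isolated), via 2,2-dimethylcyclopropanone 8 (not isolated)
Conditions: 6, n-BuLi (1.0 equiv) then t-BuLi (2.0 equiv), Et2O, −78 °C; separately 3, MeMgBr (1.0 equiv), THF, 0 °C; combine, −78 °C to rt; aq. NH4Cl
Reagents that add atoms: none
Why: Iodine–lithium exchange with retention gives a configurationally stable alkenyllithium, which should add to the cyclopropanone released from the magnesium hemiketalate (1,2-addition of an organometallic to a cyclopropanone hemiketal).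

Step 5
Reactants: 9 1-[(2Z)-4-hydroxybut-2-en-2-yl]-2,2-dimethylcyclopropan-1-ol
Product: 11 1,1,7-trimethyl-4-oxaspiro[2.4]hept-6-en-5-ol (lactol, diastereomer mixture), via hydroxy enal 10 (not isolated)
Conditions: SO3·pyridine (1.5 equiv), DMSO, i-Pr2NEt, CH2Cl2, −10 °C; aq. NaHCO3
Reagents that add atoms: none
Why: Parikh–Doering oxidation should touch only the primary allylic alcohol (the tertiary cyclopropanol has no carbinol hydrogen and no oxidising metal is present), and the cis hydroxy enal closes at once to the lactol, which locks the Z geometry.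

Step 6
Reactants: 11 1,1,7-trimethyl-4-oxaspiro[2.4]hept-6-en-5-ol
Product: 13 (4S)-4-hydroxy-2,6,6-trimethylcyclohex-2-en-1-one, via zinc homoenolate 12 (not isolated)
Conditions: Et2Zn (20 mol%), (S)-diphenyl(1-methylpyrrolidin-2-yl)methanol (22 mol%), toluene/DMSO 5:1, 40 °C; aq. NH4Cl
Reagents that add atoms: none
Why: Proposed new method: the chiral zinc amino-alkoxide exchanges onto the lactol oxygen, ring–chain opening hands zinc to the cyclopropanol oxygen of the cis enal 10, β-carbon elimination cleaves the less substituted C(O)–CH2 bond to give the primary zinc homoenolate 12 (the gem-dimethyl group excludes enolisation and β-hydride loss), and this adds 1,2 to the aldehyde before the product alkoxide is exchanged for fresh lactol, so the net change is an isomerisation. The closest known reaction types are the catalytic generation of zinc homoenolates from cyclopropanols by Et2Zn and β-amino alcohols with enantioselective C–C bond formation, the addition of zinc and titanium ester homoenolates to aldehydes, and amino-alcohol-controlled alkylzinc additions to aldehydes. The six-membered carbocycle closes by 6-exo-trig attack of the zinc-bearing CH2 on the aldehyde carbon, the cis double bond inherited from the lactol holding the two termini within reach. The new carbinol stereocentre is set by the zinc-bound amino alkoxide, which differentiates the two aldehyde faces; the (S) sense is the goal and the mirror-image ligand is used if the opposite sense is found, while both stereocentres of 11 are erased. The step needs regioselective ring opening (primary, not tertiary, alkylzinc), attack on the aldehyde instead of return to the ketone (which only regenerates the cyclopropoxide) and C–C formation faster than protonolysis of the C–Zn bond, which the intramolecular six-membered transition state and the aprotic medium should secure.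

Step 7
Reactants: 13 (4S)-4-hydroxy-2,6,6-trimethylcyclohex-2-en-1-one, 14 2-methylbut-1-en-3-yne
Product: 16 (4S)-1-(3-methylbut-3-en-1-yn-1-yl)-2,6,6-trimethylcyclohex-2-ene-1,4-diol (C-1 epimers), via lithium acetylide 15 (not isolated)
Conditions: 14 (3.2 equiv), n-BuLi (3.0 equiv), THF, −78 °C; then 13, −78 °C to 0 °C; aq. NH4Cl
Reagents that add atoms: none
Why: 1,2-Addition of a lithium acetylide to the hindered, non-enolisable enone carbonyl (the first equivalent deprotonates the hydroxyl); the new tertiary carbinol forms as an epimer mixture that converges in step 9.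

Step 8
Reactants: 16 (4S)-1-(3-methylbut-3-en-1-yn-1-yl)-2,6,6-trimethylcyclohex-2-ene-1,4-diol
Product: 17 (4S)-1-[(1E)-3-methylbuta-1,3-dien-1-yl]-2,6,6-trimethylcyclohex-2-ene-1,4-diol (C-1 epimers)
Conditions: NaAlH2(OCH2CH2OMe)2 (4 equiv), THF, 0 °C to rt; aq. KNaC4H4O6
Reagents that add atoms: none
Why: Alkoxide-directed trans-hydroalumination of the propargylic alcohol followed by protonolysis should give the (E)-alkene and leave the other alkenes untouched.

Step 9
Reactants: 17 (4S)-1-[(1E)-3-methylbuta-1,3-dien-1-yl]-2,6,6-trimethylcyclohex-2-ene-1,4-diol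
Product: 18 {(2E)-4-[(1E,4S)-4-hydroxy-2,6,6-trimethylcyclohex-2-en-1-ylidene]-2-methylbut-2-en-1-yl}triphenylphosphonium bromide (retro C14 salt)
Conditions: PPh3·HBr (1.05 equiv), CH2Cl2, 0 °C to rt
Reagents that add atoms: triphenylphosphine hydrobromide, [PH+](c1ccccc1)(c1ccccc1)c1ccccc1.[Br-]
Why: Phosphonium salt formation with allylic transposition (SN1 type): the tertiary, doubly allylic carbinol ionises to a delocalised cation that triphenylphosphine should capture at the unhindered primary terminus, which leaves the conjugated retro triene, while the secondary allylic hydroxyl is not ionised by this weak acid.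

Step 10
Reactants: 19 (2E)-3-methylpent-2-en-4-yn-1-ol (two equivalents)
Product: 21 (2E,4E,6E,8E)-3,8-dimethyldeca-2,4,6,8-tetraene-1,10-diol, via bis-zirconated dienyl alkoxide 20 (not isolated)
Conditions: Cp2Zr(H)Cl (2.2 equiv per alkyne), THF, rt; then CuCl (1.1 equiv), 0 °C to rt; aq. NH4Cl
Reagents that add atoms: none
Why: syn-Hydrozirconation of the terminal alkyne (one equivalent is consumed by the hydroxyl) gives the (E)-alkenylzirconocene, and transmetalation to copper followed by homocoupling of the alkenylcopper should join the two terminal carbons with retention of geometry.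

Step 11
Reactants: 21 (2E,4E,6E,8E)-3,8-dimethyldeca-2,4,6,8-tetraene-1,10-diol
Product: 22 (2E,4E,6E,8E)-3,8-dimethyldeca-2,4,6,8-tetraenedial (C12 dialdehyde)
Conditions: MnO2 (excess), CH2Cl2, rt, dark
Reagents that add atoms: none
Why: MnO2 oxidation is selective for allylic primary alcohols and should give the dialdehyde without touching the tetraene.

Step 12
Reactants: 18 retro C14 phosphonium bromide (2.2 equiv), 22 C12 dialdehyde
Product: 25 (3S,3'S)-eschscholtzxanthin, via phosphorus ylide 23 (not isolated), via hydroxy C26 aldehyde 24 (not isolated)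
Conditions: NaOMe (2.3 equiv), MeOH/CH2Cl2, 0 °C to rt, dark, N2; then I2 (1 mol%), CH2Cl2, rt, diffuse light; crystallisation
Reagents that add atoms: none
Why: Twofold Wittig olefination of the symmetric dialdehyde at the α-carbon of the delocalised ylide forms both new disubstituted chain double bonds in one flask (the mono-olefinated aldehyde 24 reacts on with a second ylide), the free hydroxyls are tolerated, and iodine-catalysed equilibration followed by crystallisation should deliver the all-trans isomer with both carbinol stereocentres from step 6 untouched.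

Step 13
Reactants: 25 (3S,3'S)-eschscholtzxanthin
Product: 26 CNP0202479.1 (anhydroeschscholtzxanthin, 3'S)
Conditions: dry HCl (ca. 0.01 M) in CHCl3, 0 °C, stopped at partial conversion; aq. NaHCO3; chromatography on deactivated silica, recovered 25 recycled
Reagents that add atoms: none
Why: Acid-catalysed dehydration (E1) of a polyene allylic alcohol: the polyenyl cation carries no charge on the carbons next to the gem-dimethyl carbon, so no methyl shift competes, loss of the ring CH2 proton should give the fully conjugated cyclohexadienylidene end group under thermodynamic control, and because the two ends of the C2-symmetric diol are equivalent a single dehydration at either end gives the same product, which differs strongly in polarity from the diol and from the doubly dehydrated hydrocarbon.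

Compound list
1 | 1-methoxy-2-methyl-1-(trimethylsilyloxy)prop-1-ene | CC(C)=C(OC)O[Si](C)(C)C | starting material
2 | 1-methoxy-2,2-dimethyl-1-(trimethylsilyloxy)cyclopropane (racemic) | COC1(O[Si](C)(C)C)CC1(C)C | intermediate
3 | 1-methoxy-2,2-dimethylcyclopropan-1-ol (racemic) | COC1(O)CC1(C)C | intermediate
4 | but-2-yn-1-ol | CC#CCO | starting material
5 | sodium 2,2-bis(2-methoxyethoxy)-3-methyl-2,5-dihydro-1,2-oxaluminol-2-uide (cyclic alkenylalanate, not isolated) | CC1=CCO[Al-]1(OCCOC)OCCOC.[Na+] | intermediate
6 | (2Z)-3-iodobut-2-en-1-ol | C/C(I)=C/CO | intermediate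
7 | lithium (2E)-3-lithiobut-2-en-1-olate (lithium cis to the CH2O group, not isolated) | [Li]OC/C=C(/C)[Li] | intermediate
8 | 2,2-dimethylcyclopropan-1-one (not isolated) | CC1(C)CC1=O | intermediate
9 | 1-[(2Z)-4-hydroxybut-2-en-2-yl]-2,2-dimethylcyclopropan-1-ol (racemic) | OC/C=C(/C)C1(O)CC1(C)C | intermediate
10 | (2Z)-3-(1-hydroxy-2,2-dimethylcyclopropyl)but-2-enal (not isolated) | O=C/C=C(/C)C1(O)CC1(C)C | intermediate
11 | 1,1,7-trimethyl-4-oxaspiro[2.4]hept-6-en-5-ol (diastereomer mixture) | CC1=CC(O)OC12CC2(C)C | intermediate
12 | [(4Z)-2,2,4-trimethyl-3,6-dioxohex-4-en-1-yl]zinc (S)-diphenyl(1-methylpyrrolidin-2-yl)methanolate (zinc homoenolate, not isolated) | CN1CCC[C@H]1C(O[Zn]CC(C)(C)C(=O)/C(C)=C\C=O)(c1ccccc1)c1ccccc1 | intermediate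
13 | (4S)-4-hydroxy-2,6,6-trimethylcyclohex-2-en-1-one | CC1=C[C@@H](O)CC(C)(C)C1=O | intermediate
14 | 2-methylbut-1-en-3-yne | CC(=C)C#C | starting material
15 | lithium 3-methylbut-3-en-1-yn-1-ide (not isolated) | [Li]C#CC(C)=C | intermediate
16 | (4S)-1-(3-methylbut-3-en-1-yn-1-yl)-2,6,6-trimethylcyclohex-2-ene-1,4-diol (C-1 epimers) | CC(=C)C#CC1(O)C(C)=C[C@@H](O)CC1(C)C | intermediate
17 | (4S)-1-[(1E)-3-methylbuta-1,3-dien-1-yl]-2,6,6-trimethylcyclohex-2-ene-1,4-diol (C-1 epimers) | CC(=C)/C=C/C1(O)C(C)=C[C@@H](O)CC1(C)C | intermediate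
18 | {(2E)-4-[(1E,4S)-4-hydroxy-2,6,6-trimethylcyclohex-2-en-1-ylidene]-2-methylbut-2-en-1-yl}triphenylphosphonium bromide | C\C(C[P+](c2ccccc2)(c3ccccc3)c4ccccc4)=C/C=C1/C(C)=C[C@@H](O)CC1(C)C.[Br-] | intermediate
19 | (2E)-3-methylpent-2-en-4-yn-1-ol | C#C/C(C)=C/CO | starting material
20 | (1E,3E)-5-[chlorobis(cyclopentadienyl)zirconiooxy]-3-methylpenta-1,3-dien-1-yl zirconocene chloride (not isolated) | C(/C=C(C)/C=C/[Zr](Cl)(C1C=CC=C1)C1C=CC=C1)O[Zr](Cl)(C1C=CC=C1)C1C=CC=C1 | intermediate
21 | (2E,4E,6E,8E)-3,8-dimethyldeca-2,4,6,8-tetraene-1,10-diol | OC/C=C(C)/C=C/C=C/C(C)=C/CO | intermediate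
22 | (2E,4E,6E,8E)-3,8-dimethyldeca-2,4,6,8-tetraenedial | O=C/C=C(C)/C=C/C=C/C(C)=C/C=O | intermediate
23 | {(2E)-4-[(1E,4S)-4-hydroxy-2,6,6-trimethylcyclohex-2-en-1-ylidene]-2-methylbut-2-en-1-ylidene}triphenylphosphorane (not isolated) | C\C(C=P(c2ccccc2)(c3ccccc3)c4ccccc4)=C/C=C1/C(C)=C[C@@H](O)CC1(C)C | intermediate
24 | (2E,4E,6E,8E,10E,12E)-14-[(1E,4S)-4-hydroxy-2,6,6-trimethylcyclohex-2-en-1-ylidene]-3,8,12-trimethyltetradeca-2,4,6,8,10,12-hexaenal (hydroxy C26 aldehyde, not isolated) | O=C/C=C(C)/C=C/C=C/C(C)=C/C=C/C(C)=C/C=C1/C(C)=C[C@@H](O)CC1(C)C | intermediate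
25 | (3S,3'S)-eschscholtzxanthin, (3S,3'S)-4',5'-didehydro-4,5'-retro-β,β-carotene-3,3'-diol | CC1=C[C@@H](O)CC(C)(C)\C1=C/C=C(C)/C=C/C=C(C)/C=C/C=C/C(C)=C/C=C/C(C)=C/C=C1/C(C)=C[C@@H](O)CC1(C)C | intermediate
26 | CNP0202479.1, anhydroeschscholtzxanthin (3'S) | CC1=CC=CC(C)(C)\C1=C/C=C(C)/C=C/C=C(C)/C=C/C=C/C(C)=C/C=C/C(C)=C/C=C1/C(C)=C[C@@H](O)CC1(C)C | target

Total step count: 13.
Longest linear sequence: 10 steps (steps 1, 2, 4, 5, 6, 7, 8, 9, 12, 13).

Steps most likely to fail

Step 6 (proposed new method). Protonolysis of the carbon–zinc bond, or hydride transfer between zinc lactolates, may outrun ring closure, and the facial discrimination by the amino alkoxide may be weak. The fallback uses known chemistry and sets out from lactol 11. N-Iodosuccinimide in CH2Cl2 at 0 °C opens the cyclopropanol at the CH2–C(O) bond to give (2Z)-6-iodo-3,5,5-trimethyl-4-oxohex-2-enal F1. CrCl2 with catalytic cobalt phthalocyanine Co(C32H16N8) in DMF (Nozaki–Hiyama–Kishi-type alkylchromium addition, selective for aldehydes over ketones) then forms the same CH2–CH(OH) ring bond and gives racemic 4-hydroxy-2,6,6-trimethylcyclohex-2-en-1-one F2. MnO2 oxidises this to 2,6,6-trimethylcyclohex-2-ene-1,4-dione F3, and asymmetric transfer hydrogenation of the less hindered carbonyl with RuCl(p-cymene)[(S,S)-TsDPEN] or its mirror image (whichever gives S) and HCO2H/Et3N comes back to the route at 13.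

Step 13. The second carbinol may ionise before enough diol has reacted once, so that over-dehydration to the hydrocarbon limits the mono-anhydro fraction, and acid may oligomerise the polyene. The fallback differentiates the two ends before any dehydration and sets out from 18 and 22. With the dialdehyde in threefold excess and slow addition of NaOMe (MeOH/CH2Cl2, 0 °C), the Wittig reaction should stop at the hydroxy C26 aldehyde 24, which is isolated here after I2-catalysed equilibration. Dry HCl (ca. 0.01 M) in CHCl3 at 0 °C dehydrates its only carbinol to (2E,4E,6E,8E,10E,12E,14Z)-3,8,12-trimethyl-14-(2,6,6-trimethylcyclohexa-2,4-dien-1-ylidene)tetradeca-2,4,6,8,10,12-hexaenal F4. A second Wittig reaction of F4 with 18 (NaOMe, MeOH/CH2Cl2, then I2-catalysed equilibration and crystallisation) comes back to the route at 26.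

Step 5. The free cyclopropanol may be opened oxidatively, or the lactol may be oxidised on to the lactone. The fallback sets the aldehyde oxidation level before the cyclopropanol exists and sets out from 6. MnO2 gives (2Z)-3-iodobut-2-enal F5, and HC(OMe)3 with catalytic pyridinium tosylate in MeOH gives (2Z)-3-iodo-1,1-dimethoxybut-2-ene F6. Iodine–lithium exchange (t-BuLi, Et2O, −78 °C) gives [(2E)-4,4-dimethoxybut-2-en-2-yl]lithium F7 (lithium cis to the acetal carbon), which is added to the magnesium hemiketalate of 3 as in step 4 to give 1-[(2Z)-4,4-dimethoxybut-2-en-2-yl]-2,2-dimethylcyclopropan-1-ol F8. Mild hydrolysis (pyridinium tosylate, wet acetone) comes back to the route at 11.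

Further compounds
F1 | step 6 | (2Z)-6-iodo-3,5,5-trimethyl-4-oxohex-2-enal | O=C/C=C(/C)C(=O)C(C)(C)CI
F2 | step 6 | racemic 4-hydroxy-2,6,6-trimethylcyclohex-2-en-1-one | CC1=CC(O)CC(C)(C)C1=O
F3 | step 6 | 2,6,6-trimethylcyclohex-2-ene-1,4-dione | CC1=CC(=O)CC(C)(C)C1=O
F4 | step 13 | (2E,4E,6E,8E,10E,12E,14Z)-3,8,12-trimethyl-14-(2,6,6-trimethylcyclohexa-2,4-dien-1-ylidene)tetradeca-2,4,6,8,10,12-hexaenal | O=C/C=C(C)/C=C/C=C/C(C)=C/C=C/C(C)=C/C=C1/C(C)=CC=CC1(C)C
F5 | step 5 | (2Z)-3-iodobut-2-enal | C/C(I)=C/C=O
F6 | step 5 | (2Z)-3-iodo-1,1-dimethoxybut-2-ene | C/C(I)=C/C(OC)OC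
F7 | step 5 | [(2E)-4,4-dimethoxybut-2-en-2-yl]lithium | COC(OC)/C=C(/C)[Li]
F8 | step 5 | 1-[(2Z)-4,4-dimethoxybut-2-en-2-yl]-2,2-dimethylcyclopropan-1-ol | COC(OC)/C=C(/C)C1(O)CC1(C)C
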